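**Retrosynthetic overview**

1. Numbering used throughout: C1 = ring-fusion carbon bearing CH3; C2, C3 = cyclopentane CH2; C4 = C(OH)(isopropyl); C5 = ring-fusion CH; C6 = CH–O; C7 = CH2; C8 = C(CH3)–O; C9 = CH–O; C10 = CH2.
2. Target ⇒ epoxy diol (acylation at C6–OH) ⇒ homoallylic diol (C6–OH-directed epoxidation of C8=C9, oxirane formed last) ⇒ β,γ-unsaturated ketone (C4–OH-directed reduction at C6) ⇒ trans-fused hydroazulenone with C9=C10 (alkene moved to C8=C9 by dehydrogenation and deconjugative reduction).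
3. Hydroazulenone ⇒ acyclic chloromethyl ketone: one intramolecular (4+3) cycloaddition of the oxyallyl cation C5–C6–C7 onto the diene C1=C10–C9=C8 forms C5–C1 and C7–C8, so the five- and the seven-membered ring are closed in the same operation.
4. Enabling feature: the oxygen-bearing C6 is the middle atom of the three-carbon arc C5–C6–C7 of the seven-membered ring, the other arc C8–C9–C10–C1 is four carbons long, and C1 and C5 are the fusion atoms, so C2–C3–C4 of the five-membered ring act as a three-atom tether that carries the only preset stereocentre (C4).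
5. Chloromethyl ketone ⇒ (S)-terpinen-4-ol: ozonolysis opens the cyclohexene with C4 intact; the methyl ketone end becomes the (E,E)-diene (alkyne, carboalumination, Suzuki–Miyaura coupling) and the aldehyde end the chloromethyl ketone.

Key step: step 9

Assumption: (S)-(+)-terpinen-4-ol 1 is taken to be purchasable in enantiomerically enriched form; material of lower enantiomeric purity would be upgraded before step 1.

**Step 1**
Reactants: 1 (S)-(+)-terpinen-4-ol [(1S)-4-methyl-1-(propan-2-yl)cyclohex-3-en-1-ol]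
Product: 2 triethyl{[(1S)-4-methyl-1-(propan-2-yl)cyclohex-3-en-1-yl]oxy}silane
Conditions: Et3SiOTf, 2,6-lutidine, CH2Cl2, −78 → 0 °C
Reagents that add atoms: triethylsilyl trifluoromethanesulfonate CC[Si](CC)(CC)OS(=O)(=O)C(F)(F)F
Why: Silyl ether protection of the tertiary alcohol with a silyl triflate masks the oxygen that would otherwise alkylate the later chloromethyl ketone, and no stereocentre is touched.

**Step 2**
Reactants: 2 triethyl{[(1S)-4-methyl-1-(propan-2-yl)cyclohex-3-en-1-yl]oxy}silane
Product: 4 (5S)-7,7-dimethoxy-5-(propan-2-yl)-5-[(triethylsilyl)oxy]heptan-2-one, via keto aldehyde 3 (not isolated)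
Conditions: O3, CH2Cl2/MeOH, −78 °C; Me2S, −78 → 20 °C; then HC(OMe)3, CeCl3·7H2O, 20 °C
Reagents that add atoms: ozone [O-][O+]=O; trimethyl orthoformate COC(OC)OC
Why: Ozonolysis with reductive work-up cleaves the only C=C bond of the p-menthene ring without involving the C4 stereocentre, and the cerium trichloride-mediated acetalisation should take the aldehyde in preference to the methyl ketone.

**Step 3**
Reactants: 4 (5S)-7,7-dimethoxy-5-(propan-2-yl)-5-[(triethylsilyl)oxy]heptan-2-one
Product: 6 triethyl{[(3S)-1,1-dimethoxy-3-(propan-2-yl)hept-6-yn-3-yl]oxy}silane, via enol phosphate 5 (not isolated)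
Conditions: LiN(iPr)2, THF, −78 °C; ClP(O)(OEt)2, −78 → 20 °C; then LiN(iPr)2 (2.3 equiv), THF, −78 → 20 °C
Reagents that add atoms: none
Why: Kinetic deprotonation of the methyl ketone at CH3, O-phosphorylation and base-induced elimination of the enol phosphate (ketone-to-alkyne conversion) should give the terminal alkyne without touching the acetal or the silyl ether.

**Step 4**
Reactants: 6 triethyl{[(3S)-1,1-dimethoxy-3-(propan-2-yl)hept-6-yn-3-yl]oxy}silane
Product: 8 triethyl{[(3S,6E)-7-iodo-1,1-dimethoxy-6-methyl-3-(propan-2-yl)hept-6-en-3-yl]oxy}silane, via alkenylalane 7 (not isolated)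
Conditions: Me3Al, Cp2ZrCl2, H2O (1 equiv), CH2Cl2, −30 → 0 °C; then I2, THF, −30 → 0 °C
Reagents that add atoms: trimethylaluminium C[Al](C)C; iodine II
Why: Zirconium-catalysed carboalumination adds CH3 and Al syn across the terminal alkyne with CH3 on the internal carbon, and iodinolysis of the C–Al bond with retention fixes the (E)-trisubstituted alkene that later places the C1 methyl on the inside of the diene.

**Step 5**
Reactants: 8 triethyl{[(3S,6E)-7-iodo-1,1-dimethoxy-6-methyl-3-(propan-2-yl)hept-6-en-3-yl]oxy}silane; 9 4,4,5,5-tetramethyl-2-[(1E)-prop-1-en-1-yl]-1,3,2-dioxaborolane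
Product: 10 triethyl{[(3S,6E,8E)-1,1-dimethoxy-6-methyl-3-(propan-2-yl)deca-6,8-dien-3-yl]oxy}silane
Conditions: Pd(PPh3)4 (5 mol %), 2 M aq. NaOH, THF, 50 °C
Reagents that add atoms: 4,4,5,5-tetramethyl-2-[(1E)-prop-1-en-1-yl]-1,3,2-dioxaborolane C/C=C/B1OC(C)(C)C(C)(C)O1
Why: Suzuki–Miyaura coupling proceeds with retention at both alkenyl partners and should therefore deliver the (6E,8E)-diene.

**Step 6**
Reactants: 10 triethyl{[(3S,6E,8E)-1,1-dimethoxy-6-methyl-3-(propan-2-yl)deca-6,8-dien-3-yl]oxy}silane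
Product: 11 (3S,6E,8E)-6-methyl-3-(propan-2-yl)-3-[(triethylsilyl)oxy]deca-6,8-dienal
Conditions: Et3SiOTf, 2,4,6-collidine, CH2Cl2, 0 °C; then H2O
Reagents that add atoms: water O
Why: Silyl triflate/collidine acetal cleavage (a collidinium intermediate hydrolysed by water) should unmask the aldehyde under buffered, non-protic conditions that spare the tertiary silyl ether and the diene.

**Step 7**
Reactants: 11 (3S,6E,8E)-6-methyl-3-(propan-2-yl)-3-[(triethylsilyl)oxy]deca-6,8-dienal; 12 chloroiodomethane
Product: 13 (4S,7E,9E)-1-chloro-7-methyl-4-(propan-2-yl)-4-[(triethylsilyl)oxy]undeca-7,9-dien-2-ol (both C2 epimers)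
Conditions: ICH2Cl, MeLi·LiBr, THF/Et2O, −78 °C; aq. NH4Cl, −78 °C
Reagents that add atoms: chloroiodomethane ClCI
Why: Chloromethyllithium made by iodine–lithium exchange in the presence of the aldehyde (Barbier-type carbenoid addition) adds to the carbonyl before it decomposes, and the new carbinol centre needs no control because it is oxidised in step 8.

**Step 8**
Reactants: 13 (4S,7E,9E)-1-chloro-7-methyl-4-(propan-2-yl)-4-[(triethylsilyl)oxy]undeca-7,9-dien-2-ol
Product: 14 (4S,7E,9E)-1-chloro-7-methyl-4-(propan-2-yl)-4-[(triethylsilyl)oxy]undeca-7,9-dien-2-one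
Conditions: Dess–Martin periodinane, NaHCO3, CH2Cl2, 0 → 20 °C
Reagents that add atoms: none
Why: Dess–Martin oxidation of the secondary chlorohydrin gives the α-chloro ketone under buffered, non-basic conditions that avoid epoxide closure and β-elimination of the silyloxy group.

**Step 9**
Reactants: 14 (4S,7E,9E)-1-chloro-7-methyl-4-(propan-2-yl)-4-[(triethylsilyl)oxy]undeca-7,9-dien-2-one
Product: 17 (1R,4R,5R,8R)-4-hydroxy-1,8-dimethyl-4-(propan-2-yl)-trans-bicyclo[5.3.0]dec-9-en-6-one (locants of the numbering line), via oxyallyl cation 15 (not isolated), via silyl ether cycloadduct 16 (not isolated)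
Conditions: Et3N (3 equiv), (CF3)2CHOH/CH2Cl2, 0.01 M, 0 → 20 °C; then HF·pyridine, THF, 0 → 20 °C
Reagents that add atoms: none
Why: Triethylamine removes a proton from C5 and the enolate loses chloride from C7 in the ionising, weakly nucleophilic fluoroalcohol to give the oxyallyl cation 15, which adds across the tethered diene in a (4+3) cycloaddition that forms C5–C1 and C7–C8, after which HF·pyridine cleaves the silyl ether of 16. The closest known reaction type is the intramolecular (4+3) cycloaddition of oxyallyl cations made from α-halo ketones with amine bases in fluorinated alcohols onto dienes held by a three-atom tether. The five-membered ring closes in the 5-exo mode (cation terminus C5 onto the tether-bearing diene terminus C1, C10 staying outside this ring) and the seven-membered ring closes by the suprafacial union of the three-carbon 2π cation C5–C6–C7 with the 4π diene C1=C10–C9=C8. C5 is controlled by the C4 stereocentre, because the cation should react in its W form on the face of the C3 tether with the isopropyl group turned to the side of C5–H and the smaller silyloxy oxygen to the side of the oxyallyl oxygen (allylic 1,3-strain), so that C6 ends cis to the C4 oxygen; C1 is controlled by the (E) geometry of C1=C10 (methyl inside, tether outside) combined with the extended, chair-like approach usual for three-atom tethers, which gives the trans ring fusion and puts the C1 methyl cis to the C4 oxygen; C8 follows from the (E)-propenyl terminus and is erased in step 10. The step needs (4+3) closure to win over Favorskii rearrangement, solvent capture and (3+2) closure through oxygen, which intramolecularity, high dilution and the poorly nucleophilic solvent should secure, and it needs the extended over the compact approach (the compact one would give the cis-fused C1 epimer), which the strain of the cis-fused alternative and the inside methyl group should favour. The tertiary silyl ether keeps the C4 oxygen from displacing the primary chloride before ionisation.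

**Step 10**
Reactants: 17 (1R,4R,5R,8R)-4-hydroxy-1,8-dimethyl-4-(propan-2-yl)-trans-bicyclo[5.3.0]dec-9-en-6-one
Product: 18 (1R,4R,5R)-4-hydroxy-1,8-dimethyl-4-(propan-2-yl)bicyclo[5.3.0]deca-7,9-dien-6-one
Conditions: IBX (2.5 equiv), DMSO/PhF, 70 °C
Reagents that add atoms: none
Why: IBX-mediated α,β-dehydrogenation of the ketone can only run toward C7–C8 because C5 has no β-hydrogen, which removes the C8 stereocentre and gives the linearly conjugated dienone while the tertiary alcohol stays inert.

**Step 11**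
Reactants: 18 (1R,4R,5R)-4-hydroxy-1,8-dimethyl-4-(propan-2-yl)bicyclo[5.3.0]deca-7,9-dien-6-one
Product: 20 (1R,4R,5R)-4-hydroxy-1,8-dimethyl-4-(propan-2-yl)bicyclo[5.3.0]dec-8-en-6-one, via lithium dienolate 19 (not isolated)
Conditions: Li, NH3(l)/THF, −78 °C; then solid NH4Cl, −78 °C
Reagents that add atoms: none
Why: Dissolving-metal (Birch-type) reduction of the linear dienone adds hydrogen at the δ-carbon C10 and leaves the dienolate, whose kinetic protonation at the α-carbon C7 should give the deconjugated β,γ-unsaturated ketone with the alkene at C8=C9 and without a new stereocentre.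

**Step 12**
Reactants: 20 (1R,4R,5R)-4-hydroxy-1,8-dimethyl-4-(propan-2-yl)bicyclo[5.3.0]dec-8-en-6-one
Product: 21 (1R,4R,5S,6S)-1,8-dimethyl-4-(propan-2-yl)bicyclo[5.3.0]dec-8-ene-4,6-diol
Conditions: Me4NBH(OAc)3, MeCN/AcOH, −30 °C
Reagents that add atoms: none
Why: In this Evans–Saksena reduction the C4 hydroxyl exchanges onto boron and delivers hydride within the molecule to the face of the C6 carbonyl that it occupies, which should set C6 with the new hydroxyl anti to the C4 hydroxyl and cis to C5–H.

**Step 13**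
Reactants: 21 (1R,4R,5S,6S)-1,8-dimethyl-4-(propan-2-yl)bicyclo[5.3.0]dec-8-ene-4,6-diol
Product: 22 (1R,4R,5S,6S,8R,9S)-8,9-epoxy-1,8-dimethyl-4-(propan-2-yl)bicyclo[5.3.0]decane-4,6-diol
Conditions: VO(acac)2 (5 mol %), t-BuOOH, CH2Cl2, 0 → 20 °C
Reagents that add atoms: tert-butyl hydroperoxide CC(C)(C)OO
Why: In this vanadium-catalysed hydroxyl-directed epoxidation the homoallylic C6 hydroxyl binds the metal peroxide and delivers oxygen to the face of C8=C9 syn to itself, which is also the face anti to the C1 methyl, and this sets C8 and C9.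

**Step 14**
Reactants: 22 (1R,4R,5S,6S,8R,9S)-8,9-epoxy-1,8-dimethyl-4-(propan-2-yl)bicyclo[5.3.0]decane-4,6-diol; 23 4-methoxybenzoyl chloride
Product: 24 (1R,4R,5S,6S,8R,9S)-8,9-epoxy-4-hydroxy-1,8-dimethyl-4-(propan-2-yl)bicyclo[5.3.0]dec-6-yl 4-methoxybenzoate (target)
Conditions: 4-MeOC6H4COCl, Et3N, DMAP, CH2Cl2, 0 → 20 °C
Reagents that add atoms: 4-methoxybenzoyl chloride COc1ccc(cc1)C(Cl)=O
Why: DMAP-catalysed esterification with the acid chloride should take only the secondary C6 hydroxyl because the tertiary C4 hydroxyl is too hindered, and no stereocentre changes.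

**Compound list**

1 | (S)-(+)-terpinen-4-ol | CC1=CC[C@](O)(C(C)C)CC1 | starting material
2 | triethyl{[(1S)-4-methyl-1-(propan-2-yl)cyclohex-3-en-1-yl]oxy}silane | CC1=CC[C@](O[Si](CC)(CC)CC)(C(C)C)CC1 | intermediate
3 | (3S)-6-oxo-3-(propan-2-yl)-3-[(triethylsilyl)oxy]heptanal (keto aldehyde, not isolated) | CC(=O)CC[C@@](O[Si](CC)(CC)CC)(C(C)C)CC=O | intermediate
4 | (5S)-7,7-dimethoxy-5-(propan-2-yl)-5-[(triethylsilyl)oxy]heptan-2-one | CC(=O)CC[C@@](O[Si](CC)(CC)CC)(C(C)C)CC(OC)OC | intermediate
5 | diethyl (5S)-7,7-dimethoxy-5-(propan-2-yl)-5-[(triethylsilyl)oxy]hept-1-en-2-yl phosphate (enol phosphate, not isolated) | C=C(OP(=O)(OCC)OCC)CC[C@@](O[Si](CC)(CC)CC)(C(C)C)CC(OC)OC | intermediate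
6 | triethyl{[(3S)-1,1-dimethoxy-3-(propan-2-yl)hept-6-yn-3-yl]oxy}silane | C#CCC[C@@](O[Si](CC)(CC)CC)(C(C)C)CC(OC)OC | intermediate
7 | dimethyl{(1E,5S)-7,7-dimethoxy-2-methyl-5-(propan-2-yl)-5-[(triethylsilyl)oxy]hept-1-en-1-yl}alumane (alkenylalane, not isolated) | C[Al](C)/C=C(\C)CC[C@@](O[Si](CC)(CC)CC)(C(C)C)CC(OC)OC | intermediate
8 | triethyl{[(3S,6E)-7-iodo-1,1-dimethoxy-6-methyl-3-(propan-2-yl)hept-6-en-3-yl]oxy}silane | I/C=C(\C)CC[C@@](O[Si](CC)(CC)CC)(C(C)C)CC(OC)OC | intermediate
9 | 4,4,5,5-tetramethyl-2-[(1E)-prop-1-en-1-yl]-1,3,2-dioxaborolane | C/C=C/B1OC(C)(C)C(C)(C)O1 | starting material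
10 | triethyl{[(3S,6E,8E)-1,1-dimethoxy-6-methyl-3-(propan-2-yl)deca-6,8-dien-3-yl]oxy}silane | C/C=C/C=C(\C)CC[C@@](O[Si](CC)(CC)CC)(C(C)C)CC(OC)OC | intermediate
11 | (3S,6E,8E)-6-methyl-3-(propan-2-yl)-3-[(triethylsilyl)oxy]deca-6,8-dienal | C/C=C/C=C(\C)CC[C@@](O[Si](CC)(CC)CC)(C(C)C)CC=O | intermediate
12 | chloroiodomethane | ClCI | starting material
13 | (4S,7E,9E)-1-chloro-7-methyl-4-(propan-2-yl)-4-[(triethylsilyl)oxy]undeca-7,9-dien-2-ol (both C2 epimers) | C/C=C/C=C(\C)CC[C@@](O[Si](CC)(CC)CC)(C(C)C)CC(O)CCl | intermediate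
14 | (4S,7E,9E)-1-chloro-7-methyl-4-(propan-2-yl)-4-[(triethylsilyl)oxy]undeca-7,9-dien-2-one | C/C=C/C=C(\C)CC[C@@](O[Si](CC)(CC)CC)(C(C)C)CC(=O)CCl | intermediate
15 | oxyallyl cation (2-oxidoallyl zwitterion C5–C6–C7 of 14, W form, not isolated) | C/C=C/C=C(\C)CC[C@@](O[Si](CC)(CC)CC)(C(C)C)/C=C(\[O-])[CH2+] | intermediate
16 | (1R,4R,5R,8R)-1,8-dimethyl-4-(propan-2-yl)-4-[(triethylsilyl)oxy]-trans-bicyclo[5.3.0]dec-9-en-6-one (not isolated) | O=C1C[C@@H](C)C=C[C@@]2(C)CC[C@@](O[Si](CC)(CC)CC)(C(C)C)[C@H]12 | intermediate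
17 | (1R,4R,5R,8R)-4-hydroxy-1,8-dimethyl-4-(propan-2-yl)-trans-bicyclo[5.3.0]dec-9-en-6-one | O=C1C[C@@H](C)C=C[C@@]2(C)CC[C@@](O)(C(C)C)[C@H]12 | intermediate
18 | (1R,4R,5R)-4-hydroxy-1,8-dimethyl-4-(propan-2-yl)bicyclo[5.3.0]deca-7,9-dien-6-one | O=C1C=C(C)C=C[C@@]2(C)CC[C@@](O)(C(C)C)[C@H]12 | intermediate
19 | dilithium dienolate alkoxide of 18 after hydrogen addition at C10 (not isolated) | [Li+].[Li+].[O-]C1=CC(C)=CC[C@@]2(C)CC[C@@]([O-])(C(C)C)[C@H]12 | intermediate
20 | (1R,4R,5R)-4-hydroxy-1,8-dimethyl-4-(propan-2-yl)bicyclo[5.3.0]dec-8-en-6-one | O=C1CC(C)=CC[C@@]2(C)CC[C@@](O)(C(C)C)[C@H]12 | intermediate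
21 | (1R,4R,5S,6S)-1,8-dimethyl-4-(propan-2-yl)bicyclo[5.3.0]dec-8-ene-4,6-diol | O[C@H]1CC(C)=CC[C@@]2(C)CC[C@@](O)(C(C)C)[C@H]12 | intermediate
22 | (1R,4R,5S,6S,8R,9S)-8,9-epoxy-1,8-dimethyl-4-(propan-2-yl)bicyclo[5.3.0]decane-4,6-diol | O[C@H]1C[C@@]2(C)O[C@H]2C[C@@]2(C)CC[C@@](O)(C(C)C)[C@H]12 | intermediate
23 | 4-methoxybenzoyl chloride | COc1ccc(cc1)C(Cl)=O | starting material
24 | (1R,4R,5S,6S,8R,9S)-8,9-epoxy-4-hydroxy-1,8-dimethyl-4-(propan-2-yl)bicyclo[5.3.0]dec-6-yl 4-methoxybenzoate | COc1ccc(C(=O)O[C@H]2C[C@@]3(C)O[C@H]3C[C@@]3(C)CC[C@@](O)(C(C)C)[C@H]23)cc1 | target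

Total step count: 14. Longest linear sequence: 14 steps (1 to 24); 9, 12 and 23 are purchased.

**Steps most likely to fail**

Step 9. The C5 enolate may be diverted into Favorskii rearrangement, capture by the fluoroalkoxide or loss of the β-silyloxy group, the primary chloride may ionise too slowly, and a compact approach of the diene would erode the configuration at the new quaternary C1. The fallback generates the cation without base at low temperature. It sets out from aldehyde 11: enamine-catalysed α-chlorination (N-chlorosuccinimide, L-prolinamide) should give the α-chloro aldehyde F1, MeMgBr the chlorohydrin F2, Dess–Martin oxidation the C5-chloro methyl ketone F3, and kinetic enolisation at the methyl group (LiN(iPr)2, Me3SiCl) the 2-(trimethylsilyloxy)allyl chloride F4. Ionisation of F4 with AgClO4 in MeNO2/CH2Cl2 at −78 °C gives the silyloxyallyl cation, whose (4+3) closure and loss of the trimethylsilyl group comes back to the route at 16, which is desilylated to 17 as in the second stage of step 9.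

Step 11. The dienolate may be protonated at C9 or the product may slip back into conjugation during work-up, and over-reduction of the ketone may occur. The fallback places the alkene by 1,4-addition of hydrogen instead. It sets out from dienone 18: directed 1,2-reduction with Me4NBH(OAc)3 should give the dienediol F5, and 1,4-hydrogenation of its cisoid cyclohepta-1,3-diene with (naphthalene)Cr(CO)3 under H2 adds hydrogen at C7 and C10 and leaves C8=C9, which comes back to the route at 21.

Step 12. The hindered tertiary hydroxyl may fail to exchange onto boron, so that hydride arrives from the more open face and the C6 epimer forms. The fallback uses external reduction followed by inversion. It sets out from 20: NaBH4/CeCl3 should give the 6-epi alcohol F6, Mitsunobu esterification with 4-methoxybenzoic acid (PPh3, diisopropyl azodicarboxylate) inverts C6 and gives the unsaturated ester F7, and epoxidation with mCPBA on the face anti to the C1 methyl comes back to the route at 24.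

**Further compounds**

F1 | step 9 | (6E,8E)-2-chloro-6-methyl-3-(propan-2-yl)-3-[(triethylsilyl)oxy]deca-6,8-dienal (C3 as in 11; both C2 epimers) | C/C=C/C=C(\C)CC[C@@](O[Si](CC)(CC)CC)(C(C)C)C(Cl)C=O
F2 | step 9 | (7E,9E)-3-chloro-7-methyl-4-(propan-2-yl)-4-[(triethylsilyl)oxy]undeca-7,9-dien-2-ol (C4 as in 14; epimers at C2 and C3) | C/C=C/C=C(\C)CC[C@@](O[Si](CC)(CC)CC)(C(C)C)C(Cl)C(C)O
F3 | step 9 | (7E,9E)-3-chloro-7-methyl-4-(propan-2-yl)-4-[(triethylsilyl)oxy]undeca-7,9-dien-2-one (C4 as in 14; both C3 epimers) | C/C=C/C=C(\C)CC[C@@](O[Si](CC)(CC)CC)(C(C)C)C(Cl)C(C)=O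
F4 | step 9 | (7E,9E)-3-chloro-7-methyl-4-(propan-2-yl)-4-[(triethylsilyl)oxy]-2-[(trimethylsilyl)oxy]undeca-1,7,9-triene (C4 as in 14; both C3 epimers) | C/C=C/C=C(\C)CC[C@@](O[Si](CC)(CC)CC)(C(C)C)C(Cl)C(=C)O[Si](C)(C)C
F5 | step 11 | (1R,4R,5S,6S)-1,8-dimethyl-4-(propan-2-yl)bicyclo[5.3.0]deca-7,9-diene-4,6-diol | O[C@H]1C=C(C)C=C[C@@]2(C)CC[C@@](O)(C(C)C)[C@H]12
F6 | step 12 | (1R,4R,5S,6R)-1,8-dimethyl-4-(propan-2-yl)bicyclo[5.3.0]dec-8-ene-4,6-diol | O[C@@H]1CC(C)=CC[C@@]2(C)CC[C@@](O)(C(C)C)[C@H]12
F7 | step 12 | (1R,4R,5S,6S)-4-hydroxy-1,8-dimethyl-4-(propan-2-yl)bicyclo[5.3.0]dec-8-en-6-yl 4-methoxybenzoate | COc1ccc(cc1)C(=O)O[C@H]1CC(C)=CC[C@@]2(C)CC[C@@](O)(C(C)C)[C@H]12
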